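**Assumption:** the target SMILES has no stereocentre and no stereogenic double bond, so broussoflavonol F is achiral and no enantioselective step is needed. The racemic centres in 4, 7, 14 and 15 are erased within the route. Partly reacted species of a repeated identical event (mono-MOM ether, mono-metathesis product, partly deprotected flavonols) are not numbered.

## Retrosynthetic overview
1. Target ⇒ remove three MOM ethers and make both prenyl groups from allyl groups by one double cross-metathesis ⇒ 8,3'-diallyl-3-hydroxyflavone tri-MOM ether.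
2. C3–OH ⇐ C3–B. Ring C (O1–C2 bond plus C3–B bond) ⇐ new gold-catalysed 6-endo oxyboration of an o-hydroxyaryl ynone (key step).
3. Ynone ⇐ ring A salicylaldehyde + ring B arylacetylene (acetylide addition, then MnO2).
4. Both C-allyl groups ⇐ regiospecific aromatic Claisen rearrangements. This fixes the future C8 substituent next to the OH that becomes O1, and the C3' substituent next to 4'-O.
5. Ring order: rings A and B are bought (2,4,6-trihydroxybenzaldehyde, 4-(allyloxy)benzaldehyde). Ring C is the only ring formed, in step 9.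

## Route

Step 1
Reactants: 1 2,4,6-trihydroxybenzaldehyde
Product: 2 2-hydroxy-4,6-bis(methoxymethoxy)benzaldehyde
Conditions: MOMCl (2.1 equiv), K2CO3 (2.5 equiv), acetone, 0 °C to rt
Reagents that add atoms: chloromethyl methyl ether (MOMCl), COCCl
Why: Williamson-type O-alkylation stops at the bis-ether because the last ortho OH is locked in a hydrogen bond to the aldehyde.

Step 2
Reactants: 2 2-hydroxy-4,6-bis(methoxymethoxy)benzaldehyde
Product: 3 2-(allyloxy)-4,6-bis(methoxymethoxy)benzaldehyde
Conditions: allyl bromide (1.3 equiv), K2CO3 (2 equiv), DMF, 50 °C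
Reagents that add atoms: allyl bromide, C=CCBr
Why: Williamson ether synthesis, in which carbonate in a polar solvent breaks the chelate and the phenoxide displaces bromide by SN2.

Step 3
Reactants: 3 2-(allyloxy)-4,6-bis(methoxymethoxy)benzaldehyde
Product: 5 3-allyl-2-hydroxy-4,6-bis(methoxymethoxy)benzaldehyde, via ring A ortho-dienone 4 (not isolated)
Conditions: N,N-diethylaniline, 195 °C, sealed tube
Reagents that add atoms: none
Why: Aromatic Claisen rearrangement ([3,3]-sigmatropic) delivers allyl only to C3, the sole ortho carbon bearing hydrogen, then 4 tautomerises to the chelated phenol while the MOM ethers survive the hot basic solvent.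

Step 4
Reactants: 6 4-(allyloxy)benzaldehyde
Product: 8 3-allyl-4-hydroxybenzaldehyde, via ring B ortho-dienone 7 (not isolated)
Conditions: N,N-diethylaniline, 210 °C
Reagents that add atoms: none
Why: Aromatic Claisen rearrangement gives one product because the two ortho positions are equivalent, and 7 rearomatises by tautomerisation.

Step 5
Reactants: 8 3-allyl-4-hydroxybenzaldehyde
Product: 9 3-allyl-4-(methoxymethoxy)benzaldehyde
Conditions: MOMCl (1.3 equiv), K2CO3 (2 equiv), acetone, rt
Reagents that add atoms: chloromethyl methyl ether (MOMCl), COCCl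
Why: Williamson-type O-alkylation of an acidic para-formyl phenol with a very reactive alkylating agent.

Step 6
Reactants: 9 3-allyl-4-(methoxymethoxy)benzaldehyde
Product: 11 2-allyl-4-ethynyl-1-(methoxymethoxy)benzene, via diazoalkene 10 (not isolated)
Conditions: dimethyl (1-diazo-2-oxopropyl)phosphonate (1.3 equiv), K2CO3 (2 equiv), MeOH, rt
Reagents that add atoms: dimethyl (1-diazo-2-oxopropyl)phosphonate (Ohira–Bestmann reagent), COP(=O)(OC)C(=[N+]=[N-])C(C)=O
Why: Seyferth–Gilbert homologation in the Ohira–Bestmann variant, in which Horner-type olefination gives 10, which loses N2 and undergoes a 1,2-hydrogen shift under conditions too mild to isomerise the allyl group.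

Step 7
Reactants: 11 2-allyl-4-ethynyl-1-(methoxymethoxy)benzene; 5 3-allyl-2-hydroxy-4,6-bis(methoxymethoxy)benzaldehyde
Product: 15 1-[3-allyl-2-hydroxy-4,6-bis(methoxymethoxy)phenyl]-3-[3-allyl-4-(methoxymethoxy)phenyl]prop-2-yn-1-ol (racemic), via lithium acetylide 12 (not isolated), via sodium phenoxide 13 (not isolated), via mixed dialkoxide 14 (not isolated)
Conditions: 11 (1.15 equiv), n-BuLi (1.1 equiv), THF, −78 °C; separately 5, NaH (1.05 equiv), THF, 0 °C; combine at −78 °C, warm to 0 °C; aq NH4Cl; used crude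
Reagents that add atoms: none
Why: Nucleophilic 1,2-addition of a lithium acetylide to an aldehyde, where pre-forming 13 keeps the acidic OH from quenching 12, and the new carbinol centre is formed racemic and erased in step 8.

Step 8
Reactants: 15 the propargylic alcohol from step 7
Product: 16 1-[3-allyl-2-hydroxy-4,6-bis(methoxymethoxy)phenyl]-3-[3-allyl-4-(methoxymethoxy)phenyl]prop-2-yn-1-one
Conditions: activated MnO2 (15 equiv), CH2Cl2, rt
Reagents that add atoms: none
Why: MnO2 oxidation is selective for the doubly activated benzylic-propargylic alcohol, leaves alkenes and MOM ethers alone, and gives an ynone stabilised by its internal hydrogen bond.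

Step 9
Reactants: 16 the o-hydroxyaryl ynone
Product: 19 8-allyl-2-[3-allyl-4-(methoxymethoxy)phenyl]-5,7-bis(methoxymethoxy)-3-(4,4,5,5-tetramethyl-1,3,2-dioxaborolan-2-yl)-4H-chromen-4-one, via aryl catechol borate 17 (not isolated), via 3-catecholboryl flavone 18 (not isolated)
Conditions: catecholborane (1.0 equiv), PhMe, 0 °C to rt; (IPr)Au(O2CCF3) (5 mol %, IPr = 1,3-bis(2,6-diisopropylphenyl)imidazol-2-ylidene), 50 °C; then pinacol (3 equiv), Et3N, rt; short neutral alumina plug
Reagents that add atoms: catecholborane, B1Oc2ccccc2O1; pinacol, CC(C)(O)C(C)(C)O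
Why: Proposed new method: gold-catalysed 6-endo-dig oxyboration of an o-hydroxyaryl ynone, which closes ring C (O1–C2) and makes the C3–B bond in one event. Catecholborane converts the phenol to borate 17 with loss of H2, so no proton remains to protodeaurate. Trifluoroacetate moves from gold to boron, giving a cationic monovalent gold centre that binds the alkyne and a four-coordinate borate whose aryloxide oxygen is far more nucleophilic than the neutral OMOM oxygen on the other ortho carbon. Anti attack occurs at the β-carbon because ynone polarisation, carbonyl–boron coordination and the p-alkoxyaryl donor all place positive charge there, which favours 6-endo over 5-exo closure. The resulting 3-aurated flavone carries gold on the enol-ether β-carbon, the most nucleophilic site of a chromone, and transmetalates with CF3CO2Bcat to give 18 and return the catalyst. Pinacol exchange then gives the sturdier 19. The allyl groups sit too far from the alkyne for enyne cyclisation. Closest known reaction types: gold-catalysed alkoxyboration of 2-alkynylphenols to 3-borylbenzofurans, and ICl-induced 6-endo cyclisation of o-alkoxyaryl ynones to 3-iodochromones.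

Step 10
Reactants: 19 the 3-(pinacolboryl)flavone
Product: 21 8-allyl-2-[3-allyl-4-(methoxymethoxy)phenyl]-3-hydroxy-5,7-bis(methoxymethoxy)-4H-chromen-4-one, via pinacol boric ester 20 (not isolated)
Conditions: 30% aq H2O2 (3 equiv), pH 7 phosphate buffer, THF, 0 °C to rt
Reagents that add atoms: hydrogen peroxide, OO
Why: Organoboronate oxidation (hydroperoxide ate complex, 1,2-shift of C3 from boron to oxygen, hydrolysis of 20) installs the 3-OH without touching the isolated alkenes, which dioxirane or peracid hydroxylation would epoxidise.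

Step 11
Reactants: 21 the diallyl flavonol tri-MOM ether
Product: 22 3-hydroxy-5,7-bis(methoxymethoxy)-2-[4-(methoxymethoxy)-3-(3-methylbut-2-enyl)phenyl]-8-(3-methylbut-2-enyl)-4H-chromen-4-one
Conditions: second-generation Grubbs catalyst RuCl2(=CHPh)(PCy3)(SIMes) (2 × 5 mol %, SIMes = 1,3-dimesitylimidazolidin-2-ylidene), 2-methyl-2-butene/CH2Cl2 1:1, 40 °C, sealed tube
Reagents that add atoms: 2-methyl-2-butene, CC=C(C)C
Why: Olefin cross-metathesis, in which the terminal allylarenes react fast, the large excess of 2-methyl-2-butene caps each as a trisubstituted prenyl group that does not re-enter the cycle, and propene escapes.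

Step 12
Reactants: 22 the diprenyl flavonol tri-MOM ether
Product: 23 broussoflavonol F (3,5,7,4'-tetrahydroxy-8,3'-diprenylflavone)
Conditions: HCl (1.25 M in MeOH, 0.5 equiv), MeOH, 40 °C, stopped at full conversion
Reagents that add atoms: none
Why: Acid-catalysed acetal exchange with methanol frees the three phenols, and the low acid strength and temperature keep the prenyl groups from closing onto 7-OH and 4'-OH as chromans.

## Compound list
1 | 2,4,6-trihydroxybenzaldehyde | O=Cc1c(O)cc(O)cc1O | starting material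
2 | 2-hydroxy-4,6-bis(methoxymethoxy)benzaldehyde | O=Cc1c(O)cc(OCOC)cc1OCOC | intermediate
3 | 2-(allyloxy)-4,6-bis(methoxymethoxy)benzaldehyde | C=CCOc1cc(OCOC)cc(OCOC)c1C=O | intermediate
4 | ring A ortho-dienone, 5-allyl-2,4-bis(methoxymethoxy)-6-oxocyclohexa-1,3-diene-1-carbaldehyde (racemic, formed in the flask) | O=CC1=C(OCOC)C=C(OCOC)C(CC=C)C1=O | intermediate
5 | 3-allyl-2-hydroxy-4,6-bis(methoxymethoxy)benzaldehyde | O=Cc1c(O)c(CC=C)c(OCOC)cc1OCOC | intermediate
6 | 4-(allyloxy)benzaldehyde | C=CCOc1ccc(C=O)cc1 | starting material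
7 | ring B ortho-dienone, 3-allyl-4-oxocyclohexa-1,5-diene-1-carbaldehyde (racemic, formed in the flask) | O=CC1=CC(CC=C)C(=O)C=C1 | intermediate
8 | 3-allyl-4-hydroxybenzaldehyde | O=Cc1ccc(O)c(CC=C)c1 | intermediate
9 | 3-allyl-4-(methoxymethoxy)benzaldehyde | O=Cc1ccc(OCOC)c(CC=C)c1 | intermediate
10 | diazoalkene, 2-allyl-4-(2-diazoethenyl)-1-(methoxymethoxy)benzene (formed in the flask) | C(=C=[N+]=[N-])c1ccc(OCOC)c(CC=C)c1 | intermediate
11 | 2-allyl-4-ethynyl-1-(methoxymethoxy)benzene | C#Cc1ccc(OCOC)c(CC=C)c1 | intermediate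
12 | lithium acetylide of 11 (formed in the flask) | [Li]C#Cc1ccc(OCOC)c(CC=C)c1 | intermediate
13 | sodium phenoxide of 5 (formed in the flask) | [Na+].[O-]c1c(C=O)c(OCOC)cc(OCOC)c1CC=C | intermediate
14 | mixed dialkoxide, lithium sodium salt of 15 (racemic, formed in the flask) | [Li+].[Na+].[O-]C(C#Cc1ccc(OCOC)c(CC=C)c1)c1c([O-])c(CC=C)c(OCOC)cc1OCOC | intermediate
15 | 1-[3-allyl-2-hydroxy-4,6-bis(methoxymethoxy)phenyl]-3-[3-allyl-4-(methoxymethoxy)phenyl]prop-2-yn-1-ol (racemic) | OC(C#Cc1ccc(OCOC)c(CC=C)c1)c1c(O)c(CC=C)c(OCOC)cc1OCOC | intermediate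
16 | 1-[3-allyl-2-hydroxy-4,6-bis(methoxymethoxy)phenyl]-3-[3-allyl-4-(methoxymethoxy)phenyl]prop-2-yn-1-one | O=C(C#Cc1ccc(OCOC)c(CC=C)c1)c1c(O)c(CC=C)c(OCOC)cc1OCOC | intermediate
17 | aryl catechol borate, O-(1,3,2-benzodioxaborol-2-yl) derivative of 16 (formed in the flask) | O=C(C#Cc1ccc(OCOC)c(CC=C)c1)c1c(OB2Oc3ccccc3O2)c(CC=C)c(OCOC)cc1OCOC | intermediate
18 | 3-catecholboryl flavone, 8-allyl-2-[3-allyl-4-(methoxymethoxy)phenyl]-3-(1,3,2-benzodioxaborol-2-yl)-5,7-bis(methoxymethoxy)-4H-chromen-4-one (formed in the flask) | O=c1c(B2Oc3ccccc3O2)c(-c2ccc(OCOC)c(CC=C)c2)oc2c(CC=C)c(OCOC)cc(OCOC)c12 | intermediate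
19 | 8-allyl-2-[3-allyl-4-(methoxymethoxy)phenyl]-5,7-bis(methoxymethoxy)-3-(4,4,5,5-tetramethyl-1,3,2-dioxaborolan-2-yl)-4H-chromen-4-one | O=c1c(B2OC(C)(C)C(C)(C)O2)c(-c2ccc(OCOC)c(CC=C)c2)oc2c(CC=C)c(OCOC)cc(OCOC)c12 | intermediate
20 | pinacol boric ester, 3-O-(4,4,5,5-tetramethyl-1,3,2-dioxaborolan-2-yl) derivative of 21 (formed in the flask) | O=c1c(OB2OC(C)(C)C(C)(C)O2)c(-c2ccc(OCOC)c(CC=C)c2)oc2c(CC=C)c(OCOC)cc(OCOC)c12 | intermediate
21 | 8-allyl-2-[3-allyl-4-(methoxymethoxy)phenyl]-3-hydroxy-5,7-bis(methoxymethoxy)-4H-chromen-4-one | O=c1c(O)c(-c2ccc(OCOC)c(CC=C)c2)oc2c(CC=C)c(OCOC)cc(OCOC)c12 | intermediate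
22 | 3-hydroxy-5,7-bis(methoxymethoxy)-2-[4-(methoxymethoxy)-3-(3-methylbut-2-enyl)phenyl]-8-(3-methylbut-2-enyl)-4H-chromen-4-one | O=c1c(O)c(-c2ccc(OCOC)c(CC=C(C)C)c2)oc2c(CC=C(C)C)c(OCOC)cc(OCOC)c12 | intermediate
23 | broussoflavonol F (achiral) | CC(C)=CCc1cc(-c2oc3c(CC=C(C)C)c(O)cc(O)c3c(=O)c2O)ccc1O | target

## Totals and risks
**Total step count:** 12.
**Longest linear sequence:** 9 steps (steps 1–3 or steps 4–6, then steps 7–12).

**Risk 1, step 9 (the proposed new oxyboration).**
- It could fail in four ways: 5-exo closure to a boryl aurone; stray protons giving the plain flavone; attack by the other ortho OMOM oxygen with MOM transfer; or a carbonyl–boron chelate in 17 that is too stable to react.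
- The fallback uses known chemistry. It sets out from 16 and comes back at 21.
- 16 is closed with DMAP (20 mol %) in DMF at 40 °C, a nucleophile-catalysed 6-endo oxa-Michael cyclisation, to 8,3'-diallyl-5,7,4'-tris(methoxymethoxy)flavone F1.
- LiN(i-Pr)2 in THF at −78 °C removes the acidic C3 proton to give 3-lithio-8,3'-diallyl-5,7,4'-tris(methoxymethoxy)flavone F2.
- B(OMe)3 traps this as lithium trimethoxy[8,3'-diallyl-5,7,4'-tris(methoxymethoxy)flavon-3-yl]borate F3.
- AcOH and 30% H2O2 then oxidise the C–B bond to give 21.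

**Risk 2, step 7 (acetylide addition to a deactivated phenoxide-aldehyde).**
- The product is a very electron-rich o-hydroxy carbinol that can ionise to an o-quinone methide.
- The fallback masks the phenol. It sets out from 5 (as its sodium phenoxide 13) and from lithium acetylide 12, and comes back at 16.
- 13 is silylated with chlorotriisopropylsilane in THF to 3-allyl-4,6-bis(methoxymethoxy)-2-(triisopropylsilyloxy)benzaldehyde F4.
- 12 adds to this neutral aldehyde at −78 °C to give the lithium alkoxide of the silyl carbinol F5.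
- Aqueous NH4Cl gives 1-[3-allyl-4,6-bis(methoxymethoxy)-2-(triisopropylsilyloxy)phenyl]-3-[3-allyl-4-(methoxymethoxy)phenyl]prop-2-yn-1-ol F6, which cannot form a quinone methide.
- MnO2 in CH2Cl2 gives the corresponding silyl-protected ynone F7.
- HF·pyridine in THF/pyridine at 0 °C frees the phenol under non-basic conditions, so the ynone does not cyclise, and gives 16.

**Risk 3, step 12 (acid next to prenyl groups).**
- Protonation of a prenyl alkene gives a tertiary cation that the neighbouring 7-OH or 4'-OH traps as a dimethylchroman.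
- The fallback swaps the order of events. It sets out from 21 and comes back at 23.
- 21 is deprotected first with methanolic HCl, where the allyl groups cannot give tertiary cations, to 8,3'-diallylkaempferol F8.
- The double cross-metathesis with 2-methyl-2-butene is then run last under neutral conditions, using the second-generation Hoveyda–Grubbs catalyst RuCl2(=CH-C6H4-2-O-i-Pr)(SIMes) in THF/2-methyl-2-butene at 40 °C, to give 23.

## Further compounds
F1 | step 9 | 8,3'-diallyl-5,7,4'-tris(methoxymethoxy)flavone | O=c1cc(-c2ccc(OCOC)c(CC=C)c2)oc2c(CC=C)c(OCOC)cc(OCOC)c12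
F2 | step 9 | 3-lithio-8,3'-diallyl-5,7,4'-tris(methoxymethoxy)flavone | O=c1c([Li])c(-c2ccc(OCOC)c(CC=C)c2)oc2c(CC=C)c(OCOC)cc(OCOC)c12
F3 | step 9 | lithium trimethoxy[8,3'-diallyl-5,7,4'-tris(methoxymethoxy)flavon-3-yl]borate | [Li+].CO[B-](OC)(OC)c1c(-c2ccc(OCOC)c(CC=C)c2)oc2c(CC=C)c(OCOC)cc(OCOC)c2c1=O
F4 | step 7 | 3-allyl-4,6-bis(methoxymethoxy)-2-(triisopropylsilyloxy)benzaldehyde | O=Cc1c(O[Si](C(C)C)(C(C)C)C(C)C)c(CC=C)c(OCOC)cc1OCOC
F5 | step 7 | lithium alkoxide of the silyl carbinol (racemic) | [Li+].[O-]C(C#Cc1ccc(OCOC)c(CC=C)c1)c1c(O[Si](C(C)C)(C(C)C)C(C)C)c(CC=C)c(OCOC)cc1OCOC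
F6 | step 7 | 1-[3-allyl-4,6-bis(methoxymethoxy)-2-(triisopropylsilyloxy)phenyl]-3-[3-allyl-4-(methoxymethoxy)phenyl]prop-2-yn-1-ol (racemic) | OC(C#Cc1ccc(OCOC)c(CC=C)c1)c1c(O[Si](C(C)C)(C(C)C)C(C)C)c(CC=C)c(OCOC)cc1OCOC
F7 | step 7 | silyl-protected ynone, 1-[3-allyl-4,6-bis(methoxymethoxy)-2-(triisopropylsilyloxy)phenyl]-3-[3-allyl-4-(methoxymethoxy)phenyl]prop-2-yn-1-one | O=C(C#Cc1ccc(OCOC)c(CC=C)c1)c1c(O[Si](C(C)C)(C(C)C)C(C)C)c(CC=C)c(OCOC)cc1OCOC
F8 | step 12 | 8,3'-diallylkaempferol | O=c1c(O)c(-c2ccc(O)c(CC=C)c2)oc2c(CC=C)c(O)cc(O)c12
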